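**Retrosynthetic overview**
- Target 6 ⇒ 2,3,6-tribromo-4-methylphenol 3. The benzylic C–O bond (CH3 → CH2OH) is made last, through p-quinone methide 4 and its acetate adduct 5. This is the key step and the new one.
- 3 ⇒ commercial 3-bromo-4-methylphenol 1. The two bromines ortho to OH come from electrophilic bromination, passing through the monobromination product 2.
- No ring is formed. The benzene ring is bought with 1, which already carries the bromine meta to OH that electrophilic chemistry cannot place.

Assumption: the target has no stereocentre (its SMILES carries no stereodescriptor), so it is made as the achiral compound and no stereocontrol is needed.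

**Step 1**
Reactants: 1 3-bromo-4-methylphenol
Product: 3 2,3,6-tribromo-4-methylphenol, via 2,5-dibromo-4-methylphenol 2 (not isolated)
Conditions: Br2 (2.0 equiv), CH2Cl2, 0 °C → rt
Reagents that add atoms: bromine, BrBr
Why: Electrophilic aromatic bromination: the OH group directs to its two free ortho positions (the less hindered C6 first, giving 2, then C2 between OH and Br), the para position is blocked by the methyl group, and exactly two equivalents of Br2 avoid ipso attack there; no stereocentre is formed.

**Step 2**
Reactants: 3 2,3,6-tribromo-4-methylphenol
Product: 6 2,3,6-tribromo-4-(hydroxymethyl)phenol, via p-quinone methide 4 (not isolated), via benzylic acetate 5 (not isolated)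
Conditions: DDQ (1.0 equiv), KOAc (20 mol%), AcOH, 50 °C; then evaporate, THF/pH 8 phosphate buffer (1:1, 0.02 M), rt
Reagents that add atoms: water, O (supplies the benzylic oxygen of 6); acetic acid, CC(=O)O (adds the acetoxy group of 5 only and is released again in the second stage)
Why: Proposed new method: acetate-gated dehydrogenative benzylic acetoxylation of an electron-poor p-cresol with unmasking in the same flask — catalytic acetate ionises the acidic tribromophenol (pKa about 6) to its phenolate, the form that DDQ oxidises readily, net hydride loss from the para-methyl group gives p-quinone methide 4 and DDQH2, AcOH adds 1,6 to 4 to give acetate 5, whose ester oxygen (unlike a free OH or OMe) cannot assist a second hydride loss so the oxidation holds at the alcohol level, and at pH 8 the phenolate of 5 expels acetate, re-forms 4 and is hydrated at the exocyclic carbon to 6 (no stereocentre is formed); the closest known reactions are the DDQ dehydrogenation of 2,6-dialkyl-4-methylphenols in methanol to 4-(methoxymethyl)phenols, the DDQ/AcOH benzylic acetoxylation of electron-rich alkylarenes, and the solvolysis of 4-hydroxybenzyl esters through quinone methides.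

**Compound list**
1 | 3-bromo-4-methylphenol | Cc1ccc(O)cc1Br | starting material
2 | 2,5-dibromo-4-methylphenol | Cc1cc(Br)c(O)cc1Br | intermediate
3 | 2,3,6-tribromo-4-methylphenol | Cc1cc(Br)c(O)c(Br)c1Br | intermediate
4 | 2,3,6-tribromo-4-methylidenecyclohexa-2,5-dien-1-one (p-quinone methide) | C=C1C=C(Br)C(=O)C(Br)=C1Br | intermediate
5 | (2,3,5-tribromo-4-hydroxyphenyl)methyl acetate | CC(=O)OCc1cc(Br)c(O)c(Br)c1Br | intermediate
6 | 2,3,6-tribromo-4-(hydroxymethyl)phenol | OCc1cc(Br)c(O)c(Br)c1Br | target

**Total step count:** 2
**Longest linear sequence:** 2 steps

**Steps most likely to fail** (the route has only two steps, so both are ranked; the new step comes first)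

1. Step 2 (proposed new step). Three things can go wrong:
   - DDQ may be slow on so electron-poor a phenol.
   - The intermediate phenoxyl radical may couple at a bromine-bearing ortho carbon with loss of bromide.
   - Some 5 may be oxidised further to the aldehyde level, or 4 may be captured by phenolate instead of water in the second stage (hence the dilution).

   The fallback uses only known chemistry; it sets out from 3 and comes back at 6. Compound 3 is O-acetylated (Ac2O, pyridine, cat. DMAP, rt) to 2,3,6-tribromo-4-methylphenyl acetate F1. F1 undergoes Wohl–Ziegler radical bromination (NBS 1.05 equiv, AIBN, PhCF3, 80 °C) to 2,3,6-tribromo-4-(bromomethyl)phenyl acetate F2. K2CO3 in THF/water at rt then cleaves the aryl acetate to 2,3,6-tribromo-4-(bromomethyl)phenol F3 (not isolated). Its phenolate expels bromide to give 4, and water adds to give 6. The C–O bond is thus made by substitution instead of dehydrogenation.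

2. Step 1. The second bromination, at the position flanked by OH and Br, may lag, so that a mixture of 2 and 3 forms, or local excess of Br2 may attack the methyl-bearing para carbon.

   The fallback sets out from 1 and comes back at 3. Compound 1 is deliberately over-brominated (Br2 3.2 equiv, NaOAc, AcOH/H2O, 0–5 °C). This fills both ortho positions and then adds bromine ipso at the para carbon, giving rac-2,3,4,6-tetrabromo-4-methylcyclohexa-2,5-dien-1-one F4. Aqueous NaHSO3 then removes only this "positive" ipso-bromine and returns the aromatic phenol 3. The approach changes from stoichiometric control to exhaustive bromination followed by selective reductive removal.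

**Further compounds**
F1 | step 2 | 2,3,6-tribromo-4-methylphenyl acetate | CC(=O)Oc1c(Br)cc(C)c(Br)c1Br
F2 | step 2 | 2,3,6-tribromo-4-(bromomethyl)phenyl acetate | CC(=O)Oc1c(Br)cc(CBr)c(Br)c1Br
F3 | step 2 | 2,3,6-tribromo-4-(bromomethyl)phenol | Oc1c(Br)cc(CBr)c(Br)c1Br
F4 | step 1 | rac-2,3,4,6-tetrabromo-4-methylcyclohexa-2,5-dien-1-one | CC1(Br)C=C(Br)C(=O)C(Br)=C1Br
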